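**Plan**
- Retrosynthetic cuts: first the C4(isoflavan)–C6(flavanone) bond, giving a chroman para-quinone methide and 7,4'-di-O-benzyl-(2S)-naringenin; then the C3–C1' aryl bond of the isoflavanone (ketone α-arylation); then the O-benzyl and O-silyl bonds.
- Forward order: no ring is built, since the chroman ring (7-hydroxychroman-4-one) and the flavanone (naringenin) are bought. The B-ring bromide is joined to the chromanone by α-arylation, the ketone is reduced, the phenol is freed, the two halves are coupled, and the benzyl ethers are removed.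
- Enabling feature: C4 of the chroman is para (through C4a) to the C7 phenol and ortho (through C8a) to O1, so it is the methide carbon of a para-quinone methide. Its neighbour C3–H is labile through the isoflav-3-ene tautomer. The flavanone A ring is an acylphloroglucinol whose C6 is ortho to the free, chelated 5-OH.
- Stereochemistry: C2 of the flavanone comes from (2S)-naringenin. C4 is set by a chiral Brønsted acid and C3 by dynamic kinetic resolution (anti addition, 3,4-trans) in the same step, so the racemic cis/trans carbinol suffices.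

Key step: step 8

Assumption: (2S)-naringenin is bought as the single enantiomer, and the (R)-acid is taken to favour the C4 face that leads to (4S); if the sense is the opposite, its enantiomer is used.

Step 1
Reactants: 1 2,6-dimethoxyphenol
Product: 2 2-(benzyloxy)-1,3-dimethoxybenzene
Conditions: BnBr, K2CO3, DMF, rt
Reagents that add atoms: benzyl bromide BrCc1ccccc1
Why: Williamson etherification of the phenol, which masks the B-ring hydroxyl until the final hydrogenolysis and keeps the later bromination away from the position para to it.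

Step 2
Reactants: 2 2-(benzyloxy)-1,3-dimethoxybenzene
Product: 3 2-(benzyloxy)-4-bromo-1,3-dimethoxybenzene
Conditions: NBS, MeCN, 0 °C to rt
Reagents that add atoms: N-bromosuccinimide O=C1CCC(=O)N1Br
Why: Electrophilic aromatic bromination of a 1,2,3-trialkoxybenzene should go, as with 1,2,3-trimethoxybenzene, to C4 (ortho to one methoxy and para to the other), because the central benzyloxy group is twisted out of conjugation and activates its own para position only weakly.

Step 3
Reactants: 4 7-hydroxychroman-4-one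
Product: 5 7-[(triisopropylsilyl)oxy]chroman-4-one
Conditions: TIPSCl, imidazole, DMF, rt
Reagents that add atoms: triisopropylsilyl chloride CC(C)[Si](Cl)(C(C)C)C(C)C
Why: Standard silylation of a phenol, giving a TIPS ether that should tolerate the phosphate base of step 4 and can be removed in step 6 without touching the benzyl ethers.

Step 4
Reactants: 5 7-[(triisopropylsilyl)oxy]chroman-4-one; 3 2-(benzyloxy)-4-bromo-1,3-dimethoxybenzene
Product: 6 rac-3-[3-(benzyloxy)-2,4-dimethoxyphenyl]-7-[(triisopropylsilyl)oxy]chroman-4-one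
Conditions: Pd(OAc)2 (3 mol%), XPhos (6 mol%), K3PO4, toluene, 90 °C
Reagents that add atoms: none
Why: Palladium-catalysed α-arylation of a ketone (Buchwald–Hartwig type), a known route from chroman-4-ones to isoflavanones, in which the weak phosphate base limits retro-oxa-Michael opening of the enolate and the new C3 centre may form racemic because it is reset in step 8.

Step 5
Reactants: 6 rac-3-[3-(benzyloxy)-2,4-dimethoxyphenyl]-7-[(triisopropylsilyl)oxy]chroman-4-one
Product: 7 3-[3-(benzyloxy)-2,4-dimethoxyphenyl]-7-[(triisopropylsilyl)oxy]chroman-4-ol (racemic cis/trans mixture)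
Conditions: NaBH4, MeOH–THF, 0 °C
Reagents that add atoms: none
Why: Borohydride reduction of the aryl ketone, in which the cis/trans ratio and the racemic C4 carbinol do not matter because all four stereoisomers give the same quinone methide in step 8.

Step 6
Reactants: 7 3-[3-(benzyloxy)-2,4-dimethoxyphenyl]-7-[(triisopropylsilyl)oxy]chroman-4-ol
Product: 8 3-[3-(benzyloxy)-2,4-dimethoxyphenyl]-3,4-dihydro-2H-chromene-4,7-diol (racemic cis/trans mixture)
Conditions: TBAF, AcOH, THF, 0 °C
Reagents that add atoms: none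
Why: Fluoride cleavage of the aryl silyl ether, buffered with acetic acid so that no phenoxide accumulates that could expel the benzylic hydroxyl, leaves the benzyl ether and the carbinol untouched.

Step 7
Reactants: 9 (2S)-naringenin [(2S)-5,7-dihydroxy-2-(4-hydroxyphenyl)chroman-4-one]
Product: 10 (2S)-7-(benzyloxy)-2-[4-(benzyloxy)phenyl]-5-hydroxychroman-4-one
Conditions: BnOH (2.2 equiv), PPh3, DIAD, THF, 0 °C to rt
Reagents that add atoms: benzyl alcohol OCc1ccccc1
Why: Mitsunobu etherification should alkylate the two acidic phenols (7-OH and 4'-OH) and leave the hydrogen-bonded 5-OH, and its neutral conditions avoid the base-induced ring opening to the chalcone that would racemise C2.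

Step 8
Reactants: 8 3-[3-(benzyloxy)-2,4-dimethoxyphenyl]-3,4-dihydro-2H-chromene-4,7-diol; 10 (2S)-7-(benzyloxy)-2-[4-(benzyloxy)phenyl]-5-hydroxychroman-4-one
Product: 13 (2S)-7-(benzyloxy)-2-[4-(benzyloxy)phenyl]-6-{(3R,4S)-3-[3-(benzyloxy)-2,4-dimethoxyphenyl]-7-hydroxy-3,4-dihydro-2H-chromen-4-yl}-5-hydroxychroman-4-one, via para-quinone methide 11 (not isolated), via isoflav-3-ene tautomer 12 (not isolated)
Conditions: (R)-TRIP [3,3'-bis(2,4,6-triisopropylphenyl)-BINOL hydrogenphosphate] (10 mol%), 10 (2 equiv), 5 Å MS, toluene, 40 °C, slow addition of 8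
Reagents that add atoms: none
Why: Proposed new method: the chiral phosphoric acid should ionise the para-hydroxybenzylic carbinol 8 to the para-quinone methide 11, which racemises at C3 through its phenol tautomer 12 (C3–H is allylic to the C4=C4a methide and benzylic to the B ring), while the acid, hydrogen-bonded to the C7 carbonyl of 11 and to the phenol of 10, delivers C6 of the flavanone to C4 in a 1,6-conjugate (Friedel–Crafts) addition that re-aromatises the chroman A ring. The closest known reaction type is the chiral phosphoric acid catalysed asymmetric 1,6-addition of electron-rich arenes to para-quinone methides generated in situ from racemic para-hydroxybenzyl alcohols; new here are the dynamic kinetic resolution of the adjacent C3 centre through the vinylphenol tautomer and the chelated 5-hydroxyflavanone as the arene. No ring is closed in this step. C4 (S) is set by the catalyst, which selects the face of the methide carbon, and C3 (R) by substrate control within the Curtin–Hammett pair of quinone methide enantiomers, because the arene adds anti to the C3 aryl group, so that only the 3R enantiomer is matched with the catalyst-preferred face and the 3,4-trans product results; C2 of the flavanone is carried unchanged from 9. The step needs site selectivity for C6 over C8 of 10 and for 10 over self-condensation: C6 is ortho to the only free phenol (5-OH), the position at which 5-hydroxy-7-alkoxyflavonoids take electrophiles and the only one from which the phenol proton can be relayed to the phosphate in a cyclic array, and the excess of 10 with slow addition of 8 keeps 11 and 12 dilute.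

Step 9
Reactants: 13 (2S)-7-(benzyloxy)-2-[4-(benzyloxy)phenyl]-6-{(3R,4S)-3-[3-(benzyloxy)-2,4-dimethoxyphenyl]-7-hydroxy-3,4-dihydro-2H-chromen-4-yl}-5-hydroxychroman-4-one
Product: 14 (2S)-6-[(3R,4S)-7-hydroxy-3-(3-hydroxy-2,4-dimethoxyphenyl)-3,4-dihydro-2H-chromen-4-yl]-5,7-dihydroxy-2-(4-hydroxyphenyl)chroman-4-one (target)
Conditions: H2 (1 atm), 10% Pd/C, EtOAc–MeOH, rt
Reagents that add atoms: none
Why: Catalytic hydrogenolysis of the three benzyl ethers under neutral conditions should leave the chelated aryl ketone, the cyclic benzylic ethers and the three stereocentres untouched.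

**Compound list**
1 | 2,6-dimethoxyphenol | COc1cccc(OC)c1O | starting material
2 | 2-(benzyloxy)-1,3-dimethoxybenzene | COc1cccc(OC)c1OCc1ccccc1 | intermediate
3 | 2-(benzyloxy)-4-bromo-1,3-dimethoxybenzene | COc1ccc(Br)c(OC)c1OCc1ccccc1 | intermediate
4 | 7-hydroxychroman-4-one | O=C1CCOc2cc(O)ccc12 | starting material
5 | 7-[(triisopropylsilyl)oxy]chroman-4-one | O=C1CCOc2cc(O[Si](C(C)C)(C(C)C)C(C)C)ccc12 | intermediate
6 | rac-3-[3-(benzyloxy)-2,4-dimethoxyphenyl]-7-[(triisopropylsilyl)oxy]chroman-4-one | COc1ccc(C2COc3cc(O[Si](C(C)C)(C(C)C)C(C)C)ccc3C2=O)c(OC)c1OCc1ccccc1 | intermediate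
7 | 3-[3-(benzyloxy)-2,4-dimethoxyphenyl]-7-[(triisopropylsilyl)oxy]chroman-4-ol, racemic cis/trans mixture | COc1ccc(C2COc3cc(O[Si](C(C)C)(C(C)C)C(C)C)ccc3C2O)c(OC)c1OCc1ccccc1 | intermediate
8 | 3-[3-(benzyloxy)-2,4-dimethoxyphenyl]-3,4-dihydro-2H-chromene-4,7-diol, racemic cis/trans mixture | COc1ccc(C2COc3cc(O)ccc3C2O)c(OC)c1OCc1ccccc1 | intermediate
9 | (2S)-naringenin, (2S)-5,7-dihydroxy-2-(4-hydroxyphenyl)chroman-4-one | O=C1C[C@@H](c2ccc(O)cc2)Oc2cc(O)cc(O)c12 | starting material
10 | (2S)-7-(benzyloxy)-2-[4-(benzyloxy)phenyl]-5-hydroxychroman-4-one | O=C1C[C@@H](c2ccc(OCc3ccccc3)cc2)Oc2cc(OCc3ccccc3)cc(O)c12 | intermediate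
11 | (3R)-3-[3-(benzyloxy)-2,4-dimethoxyphenyl]-2,3-dihydro-7H-chromen-7-one, para-quinone methide formed in situ and in equilibrium with its 3S enantiomer | COc1ccc([C@@H]2COC3=CC(=O)C=CC3=C2)c(OC)c1OCc1ccccc1 | intermediate
12 | 3-[3-(benzyloxy)-2,4-dimethoxyphenyl]-2H-chromen-7-ol, achiral isoflav-3-ene formed in situ | COc1ccc(C2=Cc3ccc(O)cc3OC2)c(OC)c1OCc1ccccc1 | intermediate
13 | (2S)-7-(benzyloxy)-2-[4-(benzyloxy)phenyl]-6-{(3R,4S)-3-[3-(benzyloxy)-2,4-dimethoxyphenyl]-7-hydroxy-3,4-dihydro-2H-chromen-4-yl}-5-hydroxychroman-4-one | COc1ccc([C@@H]2COc3cc(O)ccc3[C@H]2c2c(OCc4ccccc4)cc3c(c2O)C(=O)C[C@@H](c2ccc(OCc4ccccc4)cc2)O3)c(OC)c1OCc1ccccc1 | intermediate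
14 | (2S)-6-[(3R,4S)-7-hydroxy-3-(3-hydroxy-2,4-dimethoxyphenyl)-3,4-dihydro-2H-chromen-4-yl]-5,7-dihydroxy-2-(4-hydroxyphenyl)chroman-4-one | COc1ccc([C@@H]2COc3cc(O)ccc3[C@H]2c2c(O)cc3c(c2O)C(=O)C[C@@H](c2ccc(O)cc2)O3)c(OC)c1O | target

Total step count: 9. Longest linear sequence: 7 steps (steps 1, 2, 4, 5, 6, 8, 9).

**Steps most likely to fail**

1. Step 8 (Proposed new method). The catalyst may not discriminate the two faces of the methide carbon well enough, the deactivated arene may add too slowly so that the quinone methide and isoflavene condense with their own resorcinol ring, or attack may take place through C8 instead of C6. The fallback uses known chemistry, sets out from 6 and comes back at 13. It would fix C3 beforehand rather than through the catalyst, and it would not cure a C8 site-selectivity problem, since it uses the same arene 10. Noyori–Ikariya asymmetric transfer hydrogenation of 6 with dynamic kinetic resolution (RuCl[(R,R)-TsDPEN](p-cymene), HCO2H/Et3N; the (R,R) catalyst is expected to give the 4R alcohol by analogy with aryl ketones) should give the cis carbinol (3R,4R)-3-[3-(benzyloxy)-2,4-dimethoxyphenyl]-7-[(triisopropylsilyl)oxy]chroman-4-ol F1. Its silyl ether prevents quinone methide formation and so slows loss of the C3 configuration. A Lewis acid Friedel–Crafts alkylation of 10 with F1 (BF3·OEt2, CH2Cl2, −78 °C), in which the arene enters anti to the C3 aryl group, should give the trans-coupled silyl ether F2. Desilylation (TBAF, AcOH) then gives 13.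

2. Step 4. The chromanone enolate may open by retro-oxa-Michael elimination, the silyl ether may be lost, or the product may be arylated a second time. The fallback builds the isoflavone by cross-coupling instead; it sets out from 3 and comes back at 7. Miyaura borylation of 3 (B2pin2, Pd(dppf)Cl2, KOAc) gives 2-[3-(benzyloxy)-2,4-dimethoxyphenyl]-4,4,5,5-tetramethyl-1,3,2-dioxaborolane F3. In parallel, commercial 2',4'-dihydroxyacetophenone is silylated at the non-chelated 4-OH to 1-{2-hydroxy-4-[(triisopropylsilyl)oxy]phenyl}ethan-1-one F4, condensed with DMF dimethyl acetal to the enaminone F5 and cyclised with iodine to 3-iodo-7-[(triisopropylsilyl)oxy]-4H-chromen-4-one F6. Suzuki–Miyaura coupling of F3 with F6 gives the isoflavone F7, whose reduction with NaBH4 (conjugate, then carbonyl reduction) gives 7.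

3. Step 7. Alkylation may spill over to the 5-OH or stop at the monoether, and the C2 configuration may erode. The fallback changes the protecting group class; it sets out from 9 and comes back at 14. Silylation (TBSCl, imidazole, DMF), which does not touch the chelated 5-OH, gives (2S)-7-[(tert-butyldimethylsilyl)oxy]-2-{4-[(tert-butyldimethylsilyl)oxy]phenyl}-5-hydroxychroman-4-one F8. This is coupled with 8 under the conditions of step 8 to the bis-silyl ether F9. Desilylation with HF·pyridine gives the B-ring benzyl ether of the target F10, and hydrogenolysis (H2, Pd/C) gives 14.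

**Further compounds**
F1 | step 8 | (3R,4R)-3-[3-(benzyloxy)-2,4-dimethoxyphenyl]-7-[(triisopropylsilyl)oxy]chroman-4-ol | COc1ccc([C@@H]2COc3cc(O[Si](C(C)C)(C(C)C)C(C)C)ccc3[C@@H]2O)c(OC)c1OCc1ccccc1
F2 | step 8 | (2S)-7-(benzyloxy)-2-[4-(benzyloxy)phenyl]-6-{(3R,4S)-3-[3-(benzyloxy)-2,4-dimethoxyphenyl]-7-[(triisopropylsilyl)oxy]-3,4-dihydro-2H-chromen-4-yl}-5-hydroxychroman-4-one | COc1ccc([C@@H]2COc3cc(O[Si](C(C)C)(C(C)C)C(C)C)ccc3[C@H]2c2c(OCc4ccccc4)cc3c(c2O)C(=O)C[C@@H](c2ccc(OCc4ccccc4)cc2)O3)c(OC)c1OCc1ccccc1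
F3 | step 4 | 2-[3-(benzyloxy)-2,4-dimethoxyphenyl]-4,4,5,5-tetramethyl-1,3,2-dioxaborolane | COc1ccc(B2OC(C)(C)C(C)(C)O2)c(OC)c1OCc1ccccc1
F4 | step 4 | 1-{2-hydroxy-4-[(triisopropylsilyl)oxy]phenyl}ethan-1-one | CC(=O)c1ccc(O[Si](C(C)C)(C(C)C)C(C)C)cc1O
F5 | step 4 | (E)-3-(dimethylamino)-1-{2-hydroxy-4-[(triisopropylsilyl)oxy]phenyl}prop-2-en-1-one | CN(C)/C=C/C(=O)c1ccc(O[Si](C(C)C)(C(C)C)C(C)C)cc1O
F6 | step 4 | 3-iodo-7-[(triisopropylsilyl)oxy]-4H-chromen-4-one | O=c1c(I)coc2cc(O[Si](C(C)C)(C(C)C)C(C)C)ccc12
F7 | step 4 | 3-[3-(benzyloxy)-2,4-dimethoxyphenyl]-7-[(triisopropylsilyl)oxy]-4H-chromen-4-one | COc1ccc(-c2coc3cc(O[Si](C(C)C)(C(C)C)C(C)C)ccc3c2=O)c(OC)c1OCc1ccccc1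
F8 | step 7 | (2S)-7-[(tert-butyldimethylsilyl)oxy]-2-{4-[(tert-butyldimethylsilyl)oxy]phenyl}-5-hydroxychroman-4-one | O=C1C[C@@H](c2ccc(O[Si](C)(C)C(C)(C)C)cc2)Oc2cc(O[Si](C)(C)C(C)(C)C)cc(O)c12
F9 | step 7 | (2S)-6-{(3R,4S)-3-[3-(benzyloxy)-2,4-dimethoxyphenyl]-7-hydroxy-3,4-dihydro-2H-chromen-4-yl}-7-[(tert-butyldimethylsilyl)oxy]-2-{4-[(tert-butyldimethylsilyl)oxy]phenyl}-5-hydroxychroman-4-one | COc1ccc([C@@H]2COc3cc(O)ccc3[C@H]2c2c(O[Si](C)(C)C(C)(C)C)cc3c(c2O)C(=O)C[C@@H](c2ccc(O[Si](C)(C)C(C)(C)C)cc2)O3)c(OC)c1OCc1ccccc1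
F10 | step 7 | (2S)-6-{(3R,4S)-3-[3-(benzyloxy)-2,4-dimethoxyphenyl]-7-hydroxy-3,4-dihydro-2H-chromen-4-yl}-5,7-dihydroxy-2-(4-hydroxyphenyl)chroman-4-one | COc1ccc([C@@H]2COc3cc(O)ccc3[C@H]2c2c(O)cc3c(c2O)C(=O)C[C@@H](c2ccc(O)cc2)O3)c(OC)c1OCc1ccccc1
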